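**Retrosynthetic overview**
- Endgame: global deprotection. The C1 ketone of ring B comes from Markovnikov hydration and oxidation of a C1=C2 styrene-type double bond.
- Ring B is closed last, by ring-closing metathesis of a styrene/vinyl diene.
- Key C3–C4 bond: an anti-selective, catalyst-controlled carbonyl allylboration. The ring A aldehyde (fragment 1) reacts with an (E)-γ-aryl allylboronate carrying rings C and D (fragment 2), which sets C3 and C4 together.
- Fragment 2: ring D is closed first by Friedel–Crafts acylation. C4' is set by asymmetric transfer hydrogenation and C1' by benzylic oxidation. The C7' carbon arrives by aromatic Claisen rearrangement, followed by allylic acetoxylation and borylation.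
- Rings A and C are bought as arenes (3,5-dimethoxytoluene and 2-hydroxy-4-methylbenzaldehyde). Order of ring formation: D, then B.

Assumption and locants: the SMILES is read as (3R,4S,4'R), meaning aryl and OH are cis on ring B; C1–C8a is the upper tetralone (rings A/B) and C1'–C8a' is the lower tetralone (rings C/D).

**Fragment 1 (ring A aldehyde)**

Step 1
Reactants: 1 3,5-dimethoxytoluene
Product: 3 2,6-dimethoxy-4-methylbenzaldehyde, via aryllithium 2 (not isolated)
Conditions: n-BuLi, TMEDA, THF, 0 °C to rt; DMF, 0 °C; aq HCl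
Reagents that add atoms: DMF CN(C)C=O; n-BuLi [Li]CCCC (lithium of 2 only)
Why: Directed ortho-lithiation occurs at the position flanked by both methoxy groups and the aryllithium is formylated by DMF (Bouveault formylation), so one regioisomer forms and no stereocenter is involved.

Step 2
Reactants: 3 2,6-dimethoxy-4-methylbenzaldehyde
Product: 4 2,6-dihydroxy-4-methylbenzaldehyde (atranol)
Conditions: BBr3 (2.5 equiv), CH2Cl2, −78 °C to rt; H2O
Reagents that add atoms: none
Why: Lewis-acid aryl methyl ether cleavage, helped by chelation of boron to the flanking aldehyde oxygen, removes both methyl groups of this robust arene.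

Step 3
Reactants: 4 2,6-dihydroxy-4-methylbenzaldehyde
Product: 5 2-(benzyloxy)-6-hydroxy-4-methylbenzaldehyde
Conditions: BnBr (1.0 equiv), K2CO3 (1.1 equiv), acetone, reflux
Reagents that add atoms: benzyl bromide BrCc1ccccc1
Why: In this Williamson etherification the symmetrical diol can give only one mono-ether, and the remaining OH, hydrogen-bonded to the aldehyde, is alkylated much more slowly.

Step 4
Reactants: 5 2-(benzyloxy)-6-hydroxy-4-methylbenzaldehyde
Product: 6 3-(benzyloxy)-2-formyl-5-methylphenyl trifluoromethanesulfonate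
Conditions: Tf2O, pyridine, CH2Cl2, 0 °C
Reagents that add atoms: triflic anhydride O=S(=O)(OS(=O)(=O)C(F)(F)F)C(F)(F)F
Why: O-Sulfonylation of the phenol turns the future C8a position into a cross-coupling handle without affecting the aldehyde or the benzyl ether.

Step 5
Reactants: 6 3-(benzyloxy)-2-formyl-5-methylphenyl trifluoromethanesulfonate
Product: 7 2-(benzyloxy)-4-methyl-6-vinylbenzaldehyde (fragment 1)
Conditions: tributyl(vinyl)stannane, Pd(PPh3)4 (5 mol %), LiCl (3 equiv), 1,4-dioxane, 100 °C
Reagents that add atoms: tributyl(vinyl)stannane C=C[Sn](CCCC)(CCCC)CCCC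
Why: In this Stille coupling the triflate ortho to the formyl group adds readily to zerovalent palladium, chloride assists transmetalation, and the vinyl group that will become C1 is installed.

**Fragment 2 (rings C/D allylboronate)**

Step 6
Reactants: 8 2-hydroxy-4-methylbenzaldehyde
Product: 9 2-methoxy-4-methylbenzaldehyde
Conditions: MeI, K2CO3, DMF, rt
Reagents that add atoms: iodomethane CI
Why: Williamson methylation gives an ether that survives the acidic ring closure and later activates the neighbouring benzylic CH2 toward oxidation.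

Step 7
Reactants: 9 2-methoxy-4-methylbenzaldehyde; 10 (2-carboxyethyl)triphenylphosphonium bromide
Product: 12 (E)-4-(2-methoxy-4-methylphenyl)but-3-enoic acid, via ylide 11 (not isolated)
Conditions: 10 (1.2 equiv), KOt-Bu (2.5 equiv), THF, 0 °C; then 9, 0 °C to rt; aq HCl
Reagents that add atoms: KOt-Bu CC(C)(C)[O-].[K+] (potassium of 11 only)
Why: Wittig olefination with the carboxylate ylide adds the three remaining ring D carbons in one operation, and the alkene geometry (mainly E) does not matter because it is hydrogenated next.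

Step 8
Reactants: 12 (E)-4-(2-methoxy-4-methylphenyl)but-3-enoic acid
Product: 13 4-(2-methoxy-4-methylphenyl)butanoic acid
Conditions: H2 (1 atm), 10% Pd/C, EtOAc, rt
Reagents that add atoms: none
Why: Catalytic hydrogenation saturates the styrene-type double bond and leaves the arene, ether and acid unchanged.

Step 9
Reactants: 13 4-(2-methoxy-4-methylphenyl)butanoic acid
Product: 14 5-methoxy-7-methyl-3,4-dihydronaphthalen-1(2H)-one
Conditions: Eaton's reagent (7.7 wt % P2O5 in MeSO3H), rt to 50 °C
Reagents that add atoms: none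
Why: Intramolecular Friedel–Crafts acylation can close only onto the single free position ortho to the side chain (the closure that also gives 5-methoxy-1-tetralone), which forms ring D.

Step 10
Reactants: 14 5-methoxy-7-methyl-3,4-dihydronaphthalen-1(2H)-one
Product: 15 (1R)-5-methoxy-7-methyl-1,2,3,4-tetrahydronaphthalen-1-ol
Conditions: RuCl[(R,R)-TsDPEN](p-cymene) (0.5 mol %), HCO2H/Et3N 5:2, 35 °C
Reagents that add atoms: none
Why: Noyori asymmetric transfer hydrogenation of a 1-tetralone with the (R,R) catalyst delivers hydride to the face that gives the (R)-carbinol (typically 97–99% ee), and this sets C4'.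

Step 11
Reactants: 15 (1R)-5-methoxy-7-methyl-1,2,3,4-tetrahydronaphthalen-1-ol
Product: 16 (1R)-5-methoxy-7-methyl-1,2,3,4-tetrahydronaphthalen-1-yl acetate
Conditions: Ac2O, pyridine, DMAP (cat.), CH2Cl2, rt
Reagents that add atoms: acetic anhydride CC(=O)OC(C)=O
Why: O-Acylation retains configuration and the ester deactivates the carbinol C–H bond toward the coming oxidation.

Step 12
Reactants: 16 (1R)-5-methoxy-7-methyl-1,2,3,4-tetrahydronaphthalen-1-yl acetate
Product: 17 (1R)-5-methoxy-7-methyl-4-oxo-1,2,3,4-tetrahydronaphthalen-1-yl acetate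
Conditions: CrO3 (4 equiv), AcOH/H2O 9:1, 10 °C to rt
Reagents that add atoms: chromium trioxide O=[Cr](=O)=O
Why: Chromium trioxide benzylic oxidation attacks the ring CH2 that is ortho-activated by the methoxy group, whereas the aryl methyl (meta to OMe) and the acetoxy-bearing C–H react more slowly, so C1' becomes the ketone and C4' is untouched.

Step 13
Reactants: 17 (1R)-5-methoxy-7-methyl-4-oxo-1,2,3,4-tetrahydronaphthalen-1-yl acetate
Product: 18 (1R)-5-hydroxy-7-methyl-4-oxo-1,2,3,4-tetrahydronaphthalen-1-yl acetate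
Conditions: BCl3 (1.5 equiv), CH2Cl2, −78 to −10 °C; H2O
Reagents that add atoms: none
Why: In this chelation-controlled demethylation BCl3 binds between the ketone and the peri methoxy oxygen and cleaves only that O–Me bond at low temperature, and the boron-complexed electron-poor ring resists ionisation of the benzylic acetate.

Step 14
Reactants: 18 (1R)-5-hydroxy-7-methyl-4-oxo-1,2,3,4-tetrahydronaphthalen-1-yl acetate
Product: 19 (1R)-5-(allyloxy)-7-methyl-4-oxo-1,2,3,4-tetrahydronaphthalen-1-yl acetate
Conditions: allyl bromide, K2CO3, dry DMF, rt to 50 °C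
Reagents that add atoms: allyl bromide C=CCBr
Why: Williamson O-allylation of the phenoxide proceeds in aprotic medium, where the acetate is not cleaved.

Step 15
Reactants: 19 (1R)-5-(allyloxy)-7-methyl-4-oxo-1,2,3,4-tetrahydronaphthalen-1-yl acetate
Product: 21 (1R)-6-allyl-5-hydroxy-7-methyl-4-oxo-1,2,3,4-tetrahydronaphthalen-1-yl acetate, via ortho-dienone 20 (not isolated)
Conditions: N,N-diethylaniline (degassed), 190 °C
Reagents that add atoms: none
Why: The aromatic Claisen rearrangement ([3,3] shift, then tautomerisation) can deliver the allyl group only to C7', the single free ortho position, which settles the C7' versus C5' regiochemistry while the weakly basic medium leaves the acetate and C4' alone.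

Step 16
Reactants: 21 (1R)-6-allyl-5-hydroxy-7-methyl-4-oxo-1,2,3,4-tetrahydronaphthalen-1-yl acetate
Product: 22 (1R)-6-allyl-5-(benzyloxy)-7-methyl-4-oxo-1,2,3,4-tetrahydronaphthalen-1-yl acetate
Conditions: BnBr, K2CO3, dry DMF, 60 °C
Reagents that add atoms: benzyl bromide BrCc1ccccc1
Why: Williamson benzylation masks the phenol, which would otherwise cyclise onto the allyl group under the palladium oxidation that follows.

Step 17
Reactants: 22 (1R)-6-allyl-5-(benzyloxy)-7-methyl-4-oxo-1,2,3,4-tetrahydronaphthalen-1-yl acetate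
Product: 23 (1R)-6-[(E)-3-acetoxyprop-1-enyl]-5-(benzyloxy)-7-methyl-4-oxo-1,2,3,4-tetrahydronaphthalen-1-yl acetate
Conditions: Pd(OAc)2 (10 mol %), 1,4-benzoquinone (2 equiv), 4 Å MS, DMSO/AcOH 1:1, 40 °C
Reagents that add atoms: acetic acid CC(=O)O
Why: In this allylic C–H acetoxylation divalent palladium cleaves the doubly activated (allylic and benzylic) C–H bond to a π-allyl complex, acetate attacks the unhindered terminus to give the conjugated E linear acetate, benzoquinone re-oxidises zerovalent palladium, and any branched acetate converges in the next step.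

Step 18
Reactants: 23 (1R)-6-[(E)-3-acetoxyprop-1-enyl]-5-(benzyloxy)-7-methyl-4-oxo-1,2,3,4-tetrahydronaphthalen-1-yl acetate
Product: 24 (1R)-5-(benzyloxy)-7-methyl-4-oxo-6-[(E)-3-(4,4,5,5-tetramethyl-1,3,2-dioxaborolan-2-yl)prop-1-enyl]-1,2,3,4-tetrahydronaphthalen-1-yl acetate (fragment 2)
Conditions: B2pin2 (1.1 equiv), Pd(dba)2 (5 mol %), DMSO, 50 °C
Reagents that add atoms: bis(pinacolato)diboron CC1(C)OB(OC1(C)C)B1OC(C)(C)C(C)(C)O1
Why: In this Miyaura-type allylic borylation zerovalent palladium ionises the allylic acetate, the π-allyl complex transmetalates with B2pin2, and C–B bond formation at the less hindered terminus gives the conjugated E boronate, while the secondary benzylic acetate and the ketone are inert to the ligand-free catalyst.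

**Union and completion**

Step 19
Reactants: 7 2-(benzyloxy)-4-methyl-6-vinylbenzaldehyde; 24 fragment 2 allylboronate
Product: 26 (1S,2R)-1-[2-(benzyloxy)-4-methyl-6-vinylphenyl]-2-[(5R)-5-acetoxy-1-(benzyloxy)-3-methyl-8-oxo-5,6,7,8-tetrahydronaphthalen-2-yl]but-3-en-1-ol, via pinacol borate 25 (not isolated)
Conditions: (S)-TRIP [(S)-3,3'-bis(2,4,6-triisopropylphenyl)-BINOL hydrogen phosphate] (10 mol %), 4 Å MS, toluene, −30 °C to rt; aq NaHCO3
Reagents that add atoms: none
Why: This chiral-phosphoric-acid-catalysed carbonyl allylboration runs through a closed Zimmerman–Traxler chair in which the E boronate gives the anti pair (3R,4S, later 3,4-cis), (S)-TRIP directs attack to the Si face of the aldehyde (the R acid gives R carbinols from aryl aldehydes), any wrong-face adduct is a separable diastereomer because C4' is already fixed, and the hindered aryl ketone does not react with an allyl pinacol boronate.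

Step 20
Reactants: 26 homoallylic alcohol
Product: 27 (5R)-1-(benzyloxy)-2-[(1S,2R)-1-[2-(benzyloxy)-4-methyl-6-vinylphenyl]-1-(tert-butyldimethylsilyloxy)but-3-en-2-yl]-3-methyl-8-oxo-5,6,7,8-tetrahydronaphthalen-5-yl acetate
Conditions: TBSOTf (1.3 equiv), 2,6-lutidine, CH2Cl2, −78 to 0 °C
Reagents that add atoms: TBSOTf CC(C)(C)[Si](C)(C)OS(=O)(=O)C(F)(F)F
Why: Silylation with the highly electrophilic silyl triflate protects the hindered C4 carbinol, which blocks dehydrative aromatisation of the coming dihydronaphthalene and allows C1 to be oxidised selectively later.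

Step 21
Reactants: 27 silyl ether diene
Product: 28 (5R)-1-(benzyloxy)-2-[(1S,2R)-8-(benzyloxy)-1-(tert-butyldimethylsilyloxy)-6-methyl-1,2-dihydronaphthalen-2-yl]-3-methyl-8-oxo-5,6,7,8-tetrahydronaphthalen-5-yl acetate
Conditions: second-generation Grubbs catalyst RuCl2(=CHPh)(PCy3)(SIMes) (5 mol %), CH2Cl2 (0.005 M), 40 °C
Reagents that add atoms: none
Why: Ring-closing metathesis of the styrene and the terminal vinyl group closes six-membered ring B with loss of ethene, no other alkene is present, and C3 and C4 are untouched so the anti pair becomes the 3,4-cis pair.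

Step 22
Reactants: 28 dihydronaphthalene
Product: 30 (5R)-1-(benzyloxy)-2-[(1S,2R)-8-(benzyloxy)-1-(tert-butyldimethylsilyloxy)-4-hydroxy-6-methyl-1,2,3,4-tetrahydronaphthalen-2-yl]-3-methyl-8-oxo-5,6,7,8-tetrahydronaphthalen-5-yl acetate (mixture of C1 epimers), via hydroperoxide 29 (not isolated)
Conditions: Mn(dpm)3 (10 mol %), PhSiH3 (2 equiv), O2 (1 atm), i-PrOH/CH2Cl2, 0 °C to rt; then PPh3
Reagents that add atoms: dioxygen O=O
Why: In this Mukaiyama hydration (metal-hydride hydrogen-atom transfer) the manganese hydride delivers H to C2 so that the benzylic C1 radical forms and is trapped by O2, giving only C1–O regiochemistry, and the new C1 centre is an inconsequential epimer mixture that the next step erases.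

Step 23
Reactants: 30 C1 alcohol (epimer mixture)
Product: 31 4'-O-acetyl-5,8'-di-O-benzyl-4-O-TBS derivative of the target (3R,4S,4'R)
Conditions: Dess–Martin periodinane, CH2Cl2, 0 °C to rt
Reagents that add atoms: none
Why: Dess–Martin oxidation under near-neutral conditions converts both C1 epimers into one aryl ketone, and C3 (β to the new carbonyl and therefore not epimerisable) and the protected carbinols are unaffected.

Step 24
Reactants: 31 protected diketone
Product: 32 5,8'-di-O-benzyl-4-O-TBS derivative of the target (3R,4S,4'R)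
Conditions: K2CO3 (0.2 equiv), MeOH/THF, 0 °C to rt
Reagents that add atoms: none
Why: Base-catalysed transesterification (Zemplén type) removes the C4' acetate with retention, and no β-leaving group or epimerisable stereocenter is present.

Step 25
Reactants: 32 dibenzyl ether
Product: 33 4-O-TBS derivative of the target (3R,4S,4'R)
Conditions: H2 (1 atm), 10% Pd/C, EtOAc, rt
Reagents that add atoms: none
Why: Hydrogenolysis cleaves the two aryl benzyl ethers far faster than the benzylic C–OH or C–OSi bonds on the ketone-deactivated rings, and the aryl ketones persist at 1 atm in a neutral solvent.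

Step 26
Reactants: 33 silyl ether
Product: 34 (3R,4S)-3-[(5R)-1,5-dihydroxy-3-methyl-8-oxo-5,6,7,8-tetrahydronaphthalen-2-yl]-4,5-dihydroxy-7-methyl-3,4-dihydronaphthalen-1(2H)-one (target)
Conditions: HF·pyridine, pyridine/THF, 0 °C to rt
Reagents that add atoms: none
Why: Buffered fluoride desilylation breaks only the Si–O bond, so C4 keeps its configuration and the acid-sensitive 4-hydroxytetralones are not dehydrated.

**Compound list**
1 | 3,5-dimethoxytoluene | COc1cc(C)cc(OC)c1 | starting material
2 | (2,6-dimethoxy-4-methylphenyl)lithium | [Li]c1c(OC)cc(C)cc1OC | intermediate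
3 | 2,6-dimethoxy-4-methylbenzaldehyde | COc1cc(C)cc(OC)c1C=O | intermediate
4 | 2,6-dihydroxy-4-methylbenzaldehyde | Cc1cc(O)c(C=O)c(O)c1 | intermediate
5 | 2-(benzyloxy)-6-hydroxy-4-methylbenzaldehyde | Cc1cc(O)c(C=O)c(OCc2ccccc2)c1 | intermediate
6 | 3-(benzyloxy)-2-formyl-5-methylphenyl triflate | Cc1cc(OCc2ccccc2)c(C=O)c(OS(=O)(=O)C(F)(F)F)c1 | intermediate
7 | 2-(benzyloxy)-4-methyl-6-vinylbenzaldehyde | C=Cc1cc(C)cc(OCc2ccccc2)c1C=O | intermediate
8 | 2-hydroxy-4-methylbenzaldehyde | Cc1ccc(C=O)c(O)c1 | starting material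
9 | 2-methoxy-4-methylbenzaldehyde | COc1cc(C)ccc1C=O | intermediate
10 | (2-carboxyethyl)triphenylphosphonium bromide | OC(=O)CC[P+](c1ccccc1)(c1ccccc1)c1ccccc1.[Br-] | starting material
11 | potassium 3-(triphenylphosphoranylidene)propanoate | [K+].[O-]C(=O)CC=P(c1ccccc1)(c1ccccc1)c1ccccc1 | intermediate
12 | (E)-4-(2-methoxy-4-methylphenyl)but-3-enoic acid | COc1cc(C)ccc1/C=C/CC(=O)O | intermediate
13 | 4-(2-methoxy-4-methylphenyl)butanoic acid | COc1cc(C)ccc1CCCC(=O)O | intermediate
14 | 5-methoxy-7-methyl-1-tetralone | COc1cc(C)cc2C(=O)CCCc12 | intermediate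
15 | (1R)-5-methoxy-7-methyl-1,2,3,4-tetrahydronaphthalen-1-ol | O[C@@H]1CCCc2c(OC)cc(C)cc12 | intermediate
16 | (1R)-5-methoxy-7-methyl-1,2,3,4-tetrahydronaphthalen-1-yl acetate | CC(=O)O[C@@H]1CCCc2c(OC)cc(C)cc12 | intermediate
17 | (1R)-5-methoxy-7-methyl-4-oxo-1,2,3,4-tetrahydronaphthalen-1-yl acetate | CC(=O)O[C@@H]1CCC(=O)c2c(OC)cc(C)cc12 | intermediate
18 | (1R)-5-hydroxy-7-methyl-4-oxo-1,2,3,4-tetrahydronaphthalen-1-yl acetate | CC(=O)O[C@@H]1CCC(=O)c2c(O)cc(C)cc12 | intermediate
19 | (1R)-5-(allyloxy)-7-methyl-4-oxo-1,2,3,4-tetrahydronaphthalen-1-yl acetate | CC(=O)O[C@@H]1CCC(=O)c2c(OCC=C)cc(C)cc12 | intermediate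
20 | ortho-dienone of the Claisen shift (C7' sp3, bearing allyl and H; C8' ketone) | CC(=O)O[C@@H]1CCC(=O)C2=C1C=C(C)C(CC=C)C2=O | intermediate
21 | (1R)-6-allyl-5-hydroxy-7-methyl-4-oxo-1,2,3,4-tetrahydronaphthalen-1-yl acetate | CC(=O)O[C@@H]1CCC(=O)c2c(O)c(CC=C)c(C)cc12 | intermediate
22 | (1R)-6-allyl-5-(benzyloxy)-7-methyl-4-oxo-1,2,3,4-tetrahydronaphthalen-1-yl acetate | CC(=O)O[C@@H]1CCC(=O)c2c(OCc3ccccc3)c(CC=C)c(C)cc12 | intermediate
23 | (1R,E)-cinnamyl-type acetate | CC(=O)OC/C=C/c1c(C)cc2c(c1OCc3ccccc3)C(=O)CC[C@H]2OC(C)=O | intermediate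
24 | (1R,E)-allyl pinacol boronate (fragment 2) | CC1(C)OB(C/C=C/c2c(C)cc3c(c2OCc4ccccc4)C(=O)CC[C@H]3OC(C)=O)OC1(C)C | intermediate
25 | pinacol borate of 26 (3R,4S,4'R) | C=C[C@H](c1c(C)cc2c(c1OCc3ccccc3)C(=O)CC[C@H]2OC(C)=O)[C@H](OB6OC(C)(C)C(C)(C)O6)c4c(C=C)cc(C)cc4OCc5ccccc5 | intermediate
26 | anti homoallylic alcohol (3R,4S,4'R) | C=C[C@H](c1c(C)cc2c(c1OCc3ccccc3)C(=O)CC[C@H]2OC(C)=O)[C@H](O)c4c(C=C)cc(C)cc4OCc5ccccc5 | intermediate
27 | TBS ether of 26 (3R,4S,4'R) | C=C[C@H](c1c(C)cc2c(c1OCc3ccccc3)C(=O)CC[C@H]2OC(C)=O)[C@H](O[Si](C)(C)C(C)(C)C)c4c(C=C)cc(C)cc4OCc5ccccc5 | intermediate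
28 | 3,4-cis dihydronaphthalene with C1=C2 (3R,4S,4'R) | Cc1cc(OCc2ccccc2)c3c(c1)C=C[C@H](c4c(C)cc5c(c4OCc6ccccc6)C(=O)CC[C@H]5OC(C)=O)[C@@H]3O[Si](C)(C)C(C)(C)C | intermediate
29 | C1 hydroperoxide (C1 epimers; 3R,4S,4'R) | Cc1cc(OCc2ccccc2)c3c(c1)C(OO)C[C@H](c4c(C)cc5c(c4OCc6ccccc6)C(=O)CC[C@H]5OC(C)=O)[C@@H]3O[Si](C)(C)C(C)(C)C | intermediate
30 | C1 alcohol (C1 epimers; 3R,4S,4'R) | Cc1cc(OCc2ccccc2)c3c(c1)C(O)C[C@H](c4c(C)cc5c(c4OCc6ccccc6)C(=O)CC[C@H]5OC(C)=O)[C@@H]3O[Si](C)(C)C(C)(C)C | intermediate
31 | 4'-O-acetyl-5,8'-di-O-benzyl-4-O-TBS target | Cc1cc(OCc2ccccc2)c3c(c1)C(=O)C[C@H](c4c(C)cc5c(c4OCc6ccccc6)C(=O)CC[C@H]5OC(C)=O)[C@@H]3O[Si](C)(C)C(C)(C)C | intermediate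
32 | 5,8'-di-O-benzyl-4-O-TBS target | Cc1cc(OCc2ccccc2)c3c(c1)C(=O)C[C@H](c4c(C)cc5c(c4OCc6ccccc6)C(=O)CC[C@H]5O)[C@@H]3O[Si](C)(C)C(C)(C)C | intermediate
33 | 4-O-TBS target | Cc1cc(O)c3c(c1)C(=O)C[C@H](c4c(C)cc5c(c4O)C(=O)CC[C@H]5O)[C@@H]3O[Si](C)(C)C(C)(C)C | intermediate
34 | CNP0228272.3 (3R,4S,4'R) | Cc1cc(O)c2c(c1)C(=O)C[C@H](c1c(C)cc3c(c1O)C(=O)CC[C@H]3O)[C@@H]2O | target

**Totals**
- Total step count: 26.
- Longest linear sequence: 21 steps (steps 6–26). The fragment 1 branch is 5 steps (steps 1–5).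

**Three steps most likely to fail**

Step 12 (benzylic oxidation). The risks are over-oxidation of the anisole ring and attack at the aryl methyl group. The fallback sets out from 14 and comes back at 17, and it brings in the C1' oxygen by phenol oxidation instead of C–H oxidation. Tetralone 14 is dehydrogenated with DDQ (dioxane, reflux) to 5-methoxy-7-methylnaphthalen-1-ol F1. PhI(OAc)2 (2.2 equiv) in MeOH oxidises F1 para to the OH, giving the quinone monoketal 4,4,5-trimethoxy-7-methylnaphthalen-1(4H)-one F2. Hydrogenation of the enone double bond (H2, Pd/C, EtOAc, trace Et3N) gives 4,4,5-trimethoxy-7-methyl-3,4-dihydronaphthalen-1(2H)-one F3. Reduction with (S)-Me-CBS oxazaborolidine and BH3·SMe2 gives (1R)-4,4,5-trimethoxy-7-methyl-1,2,3,4-tetrahydronaphthalen-1-ol F4. Ac2O/pyridine converts F4 into (1R)-4,4,5-trimethoxy-7-methyl-1,2,3,4-tetrahydronaphthalen-1-yl acetate F5, and PPTS in wet acetone unmasks the ketal to give 17.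

Step 17 (allylic C–H acetoxylation of a doubly ortho-substituted allyl arene). The risks are slow π-allyl formation and Wacker-type ketone formation. The fallback sets out from 22 and comes back at 24, replacing C–H oxidation and borylation by metathesis. Compound 22 is isomerised with RuHCl(CO)(PPh3)3 (toluene, 80 °C) to (1R)-5-(benzyloxy)-7-methyl-4-oxo-6-[(E)-prop-1-enyl]-1,2,3,4-tetrahydronaphthalen-1-yl acetate F6. Cross-metathesis of F6 with excess allyl pinacol boronate uses the second-generation Hoveyda–Grubbs catalyst RuCl2(=CH-C6H4-2-O-i-Pr)(SIMes) in CH2Cl2 at 40 °C. This gives 24 directly and bypasses 23 and step 18.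

Step 19 (allylboration between two doubly ortho-substituted partners). The risks are low rate and weak facial control. The fallback sets out from 24 (with 7) and comes back at 26. It uses a more reactive allylboron species and relies on the resident C4' centre instead of the catalyst. KHF2 in MeOH/H2O converts 24 into potassium trifluoro[(E)-3-aryl-allyl]borate F7. F7 adds to 7 under phase-transfer conditions (n-Bu4NI cat., CH2Cl2/H2O, rt) through the same closed chair, so E still gives anti. The products are 26 and its (3S,4R,4'R) anti diastereomer F8. They are separated by chromatography because they are diastereomers, not enantiomers.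

**Further compounds**
F1 | step 12 | 5-methoxy-7-methylnaphthalen-1-ol | COc1cc(C)cc2c(O)cccc12
F2 | step 12 | 4,4,5-trimethoxy-7-methylnaphthalen-1(4H)-one | COc1cc(C)cc2C(=O)C=CC(OC)(OC)c12
F3 | step 12 | 4,4,5-trimethoxy-7-methyl-3,4-dihydronaphthalen-1(2H)-one | COc1cc(C)cc2C(=O)CCC(OC)(OC)c12
F4 | step 12 | (1R)-4,4,5-trimethoxy-7-methyl-1,2,3,4-tetrahydronaphthalen-1-ol | O[C@@H]1CCC(OC)(OC)c2c(OC)cc(C)cc12
F5 | step 12 | (1R)-4,4,5-trimethoxy-7-methyl-1,2,3,4-tetrahydronaphthalen-1-yl acetate | CC(=O)O[C@@H]1CCC(OC)(OC)c2c(OC)cc(C)cc12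
F6 | step 17 | (1R)-5-(benzyloxy)-7-methyl-4-oxo-6-[(E)-prop-1-enyl]-1,2,3,4-tetrahydronaphthalen-1-yl acetate | C/C=C/c1c(C)cc2c(c1OCc3ccccc3)C(=O)CC[C@H]2OC(C)=O
F7 | step 19 | potassium trifluoro[(E)-3-aryl-allyl]borate derived from 24 | [K+].F[B-](F)(F)C/C=C/c1c(C)cc2c(c1OCc3ccccc3)C(=O)CC[C@H]2OC(C)=O
F8 | step 19 | (3S,4R,4'R) anti diastereomer of 26 | C=C[C@@H](c1c(C)cc2c(c1OCc3ccccc3)C(=O)CC[C@H]2OC(C)=O)[C@@H](O)c4c(C=C)cc(C)cc4OCc5ccccc5
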